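**Retrosynthetic overview**
1. Acid 43 ⇐ methyl ester 41 (lipase hydrolysis at pH 7) ⇐ C3–CH2 bond made by adding a silyl ketene acetal to the peroxycarbenium ion from 3-methoxy-1,2-dioxolane 38.
2. The 1,2-dioxolane is the last ring formed (5-exo closure of a β-hydroperoxy ketone); its C5–OOH comes from opening a 2,2-disubstituted oxetane with H2O2 with inversion.
3. Oxetane (second ring) ⇐ 1,3-diol ⇐ hydride opening of a Sharpless epoxide (first ring) of an (E)-trisubstituted allylic alcohol; this fixes C5.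
4. The allylic alcohols come from Zr-catalysed carboalumination of terminal alkynes; two Ru–BINAP hydrogenations (S ligand, then R ligand), linked by oxidation/Ohira–Bestmann homologation, build the anti-1,3-dimethyl chain.
5. Start: (8-bromooctyl)benzene + lithium acetylide; the benzene ring is bought in.

Assumption: paraformaldehyde is written as its monomer, the centres written without descriptor in 34, 37 and 38 are carried as epimer mixtures, and 1, 11 and 39 are taken as catalogue items.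

**Route**

Step 1
Reactants: 1 (8-bromooctyl)benzene; 2 lithium acetylide–ethylenediamine complex
Product: 3 10-phenyldec-1-yne
Conditions: LiC≡CH·H2NCH2CH2NH2, DMSO, 10 → 25 °C
Reagents that add atoms: lithium acetylide–ethylenediamine complex [Li]C#C.NCCN
Why: SN2 alkylation of the acetylide by an unhindered primary bromide in DMSO; no stereocentre is involved.

Step 2
Reactants: 3 10-phenyldec-1-yne; 4 trimethylaluminium; 5 paraformaldehyde
Product: 8 (2E)-3-methyl-11-phenylundec-2-en-1-ol, via alkenylalane 6 (not isolated), via lithium alkenylaluminate 7 (not isolated)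
Conditions: AlMe3 (2 equiv), Cp2ZrCl2 (0.2 equiv), CH2Cl2, 0 → 23 °C; then n-BuLi, THF, −78 °C; (CH2O)n, → 23 °C; aq. HCl
Reagents that add atoms: trimethylaluminium C[Al](C)C; paraformaldehyde C=O
Why: Negishi zirconium-catalysed methylalumination adds CH3 and Al syn across the alkyne (CH3 to the internal carbon), and the aluminate adds to formaldehyde with retention, so only the 2E allylic alcohol forms.

Step 3
Reactants: 8 (2E)-3-methyl-11-phenylundec-2-en-1-ol
Product: 9 (3R)-3-methyl-11-phenylundecan-1-ol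
Conditions: H2 (100 atm), Ru(OAc)2[(S)-BINAP] (0.5 mol %), MeOH–H2O 95:5, 20 °C
Reagents that add atoms: none
Why: Noyori hydroxyl-directed asymmetric hydrogenation; the (S)-BINAP complex reduces (E)-3-methyl-2-alken-1-ols on the face that gives the 3R alcohol (as geraniol gives (R)-citronellol), creating the first stereocentre from achiral material.

Step 4
Reactants: 9 (3R)-3-methyl-11-phenylundecan-1-ol
Product: 10 (3R)-3-methyl-11-phenylundecanal
Conditions: TEMPO (10 mol %), PhI(OAc)2 (1.1 equiv), CH2Cl2, 23 °C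
Reagents that add atoms: none
Why: Oxoammonium (TEMPO) oxidation stops at the aldehyde, and the β-stereocentre cannot epimerise.

Step 5
Reactants: 10 (3R)-3-methyl-11-phenylundecanal; 11 dimethyl (1-diazo-2-oxopropyl)phosphonate
Product: 12 (4R)-4-methyl-12-phenyldodec-1-yne
Conditions: K2CO3, MeOH, 0 → 23 °C
Reagents that add atoms: dimethyl (1-diazo-2-oxopropyl)phosphonate CC(=O)C(=[N+]=[N-])P(=O)(OC)OC
Why: Ohira–Bestmann (Seyferth–Gilbert) homologation turns the aldehyde carbon into the internal alkyne carbon under mild base, leaving the remote stereocentre alone.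

Step 6
Reactants: 12 (4R)-4-methyl-12-phenyldodec-1-yne; 4 trimethylaluminium; 5 paraformaldehyde
Product: 15 (2E,5R)-3,5-dimethyl-13-phenyltridec-2-en-1-ol, via alkenylalane 13 (not isolated), via lithium alkenylaluminate 14 (not isolated)
Conditions: AlMe3 (2 equiv), Cp2ZrCl2 (0.2 equiv), CH2Cl2, 0 → 23 °C; then n-BuLi, THF, −78 °C; (CH2O)n, → 23 °C; aq. HCl
Reagents that add atoms: trimethylaluminium C[Al](C)C; paraformaldehyde C=O
Why: The same Negishi carboalumination/formaldehyde trapping gives the 2E alkene stereospecifically; the 5R centre is not touched.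

Step 7
Reactants: 15 (2E,5R)-3,5-dimethyl-13-phenyltridec-2-en-1-ol
Product: 16 (3S,5R)-3,5-dimethyl-13-phenyltridecan-1-ol
Conditions: H2 (100 atm), Ru(OAc)2[(R)-BINAP] (0.5 mol %), MeOH–H2O 95:5, 20 °C
Reagents that add atoms: none
Why: Noyori hydrogenation with the enantiomeric (R)-BINAP complex sets 3S under hydroxyl-directed catalyst control, which gives the anti-1,3-dimethyl relationship.

Step 8
Reactants: 16 (3S,5R)-3,5-dimethyl-13-phenyltridecan-1-ol
Product: 17 (3S,5R)-3,5-dimethyl-13-phenyltridecanal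
Conditions: TEMPO (10 mol %), PhI(OAc)2 (1.1 equiv), CH2Cl2, 23 °C
Reagents that add atoms: none
Why: TEMPO oxidation to the aldehyde; both stereocentres are β or further from the carbonyl and cannot epimerise.

Step 9
Reactants: 17 (3S,5R)-3,5-dimethyl-13-phenyltridecanal; 11 dimethyl (1-diazo-2-oxopropyl)phosphonate
Product: 18 (4S,6R)-4,6-dimethyl-14-phenyltetradec-1-yne
Conditions: K2CO3, MeOH, 0 → 23 °C
Reagents that add atoms: dimethyl (1-diazo-2-oxopropyl)phosphonate CC(=O)C(=[N+]=[N-])P(=O)(OC)OC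
Why: Ohira–Bestmann homologation as in step 5; no stereocentre is affected.

Step 10
Reactants: 18 (4S,6R)-4,6-dimethyl-14-phenyltetradec-1-yne; 4 trimethylaluminium; 5 paraformaldehyde
Product: 21 (2E,5S,7R)-3,5,7-trimethyl-15-phenylpentadec-2-en-1-ol, via alkenylalane 19 (not isolated), via lithium alkenylaluminate 20 (not isolated)
Conditions: AlMe3 (2 equiv), Cp2ZrCl2 (0.2 equiv), CH2Cl2, 0 → 23 °C; then n-BuLi, THF, −78 °C; (CH2O)n, → 23 °C; aq. HCl
Reagents that add atoms: trimethylaluminium C[Al](C)C; paraformaldehyde C=O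
Why: Negishi carboalumination gives the (E)-trisubstituted allylic alcohol needed for the epoxidation; existing centres are untouched.

Step 11
Reactants: 21 (2E,5S,7R)-3,5,7-trimethyl-15-phenylpentadec-2-en-1-ol; 22 tert-butyl hydroperoxide
Product: 23 [(2S,3S)-3-[(2S,4R)-2,4-dimethyl-12-phenyldodecyl]-3-methyloxiran-2-yl]methanol
Conditions: Ti(OiPr)4 (10 mol %), L-(+)-diethyl tartrate (12 mol %), t-BuOOH (2 equiv, decane), 4 Å sieves, CH2Cl2, −20 °C
Reagents that add atoms: tert-butyl hydroperoxide CC(C)(C)OO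
Why: Sharpless asymmetric epoxidation; with L-(+)-diethyl tartrate an (E)-3-methyl-2-alken-1-ol gives the (2S,3S)-epoxide (as geraniol does), reagent control overriding the remote methyl centres, and this fixes the oxygen-bearing carbon that becomes C5.

Step 12
Reactants: 23 [(2S,3S)-3-[(2S,4R)-2,4-dimethyl-12-phenyldodecyl]-3-methyloxiran-2-yl]methanol
Product: 24 (3S,5S,7R)-3,5,7-trimethyl-15-phenylpentadecane-1,3-diol
Conditions: NaAlH2(OCH2CH2OCH3)2, THF, 0 → 23 °C; aq. NaOH
Reagents that add atoms: none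
Why: The aluminate bound to the hydroxyl delivers hydride intramolecularly to C2 of the 2,3-epoxy alcohol, so the tertiary C–O bond and its configuration survive and the 1,3-diol forms.

Step 13
Reactants: 24 (3S,5S,7R)-3,5,7-trimethyl-15-phenylpentadecane-1,3-diol; 25 4-methylbenzenesulfonyl chloride
Product: 26 (3S,5S,7R)-3-hydroxy-3,5,7-trimethyl-15-phenylpentadecyl 4-methylbenzenesulfonate
Conditions: TsCl (1.1 equiv), Et3N, DMAP (cat.), CH2Cl2, 0 °C
Reagents that add atoms: 4-methylbenzenesulfonyl chloride Cc1ccc(cc1)S(=O)(=O)Cl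
Why: Sulfonylation is selective for the primary hydroxyl; the tertiary one is too hindered to react.

Step 14
Reactants: 26 (3S,5S,7R)-3-hydroxy-3,5,7-trimethyl-15-phenylpentadecyl 4-methylbenzenesulfonate
Product: 27 (2S)-2-[(2S,4R)-2,4-dimethyl-12-phenyldodecyl]-2-methyloxetane
Conditions: KOtBu (1.5 equiv), THF, 0 → 23 °C
Reagents that add atoms: none
Why: Intramolecular Williamson etherification (4-exo-tet) of the tertiary alkoxide onto the primary tosylate; the C–O bond at the stereocentre is not broken, so configuration is retained.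

Step 15
Reactants: 27 (2S)-2-[(2S,4R)-2,4-dimethyl-12-phenyldodecyl]-2-methyloxetane; 28 hydrogen peroxide
Product: 29 (3R,5S,7R)-3-hydroperoxy-3,5,7-trimethyl-15-phenylpentadecan-1-ol
Conditions: anhydrous H2O2 in Et2O (10 equiv), TMSOTf (0.3 equiv), Et2O, −78 → 0 °C
Reagents that add atoms: hydrogen peroxide OO
Why: Lewis-acid-activated perhydrolysis of the oxetane occurs at the tertiary carbon with inversion (contact-ion-pair ring opening), turning the 2S oxetane carbon into the 3R hydroperoxide carbon that is C5 of the target.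

Step 16
Reactants: 29 (3R,5S,7R)-3-hydroperoxy-3,5,7-trimethyl-15-phenylpentadecan-1-ol; 30 2-methoxypropene
Product: 31 (3R,5S,7R)-3-[(2-methoxypropan-2-yl)peroxy]-3,5,7-trimethyl-15-phenylpentadecan-1-ol
Conditions: 2-methoxypropene (1.2 equiv), PPTS (5 mol %), CH2Cl2, 0 °C
Reagents that add atoms: 2-methoxypropene COC(C)=C
Why: Acid-catalysed addition of the hydroperoxide (more acidic and more nucleophilic than the alcohol) to the enol ether gives the peroxyketal, masking OOH for the next three steps.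

Step 17
Reactants: 31 (3R,5S,7R)-3-[(2-methoxypropan-2-yl)peroxy]-3,5,7-trimethyl-15-phenylpentadecan-1-ol
Product: 32 (3R,5S,7R)-3-[(2-methoxypropan-2-yl)peroxy]-3,5,7-trimethyl-15-phenylpentadecanal
Conditions: Dess–Martin periodinane, NaHCO3, CH2Cl2, 0 → 23 °C
Reagents that add atoms: none
Why: Buffered Dess–Martin oxidation gives the aldehyde without acid that would cleave the peroxyketal or base that would eliminate the β-peroxide.

Step 18
Reactants: 32 (3R,5S,7R)-3-[(2-methoxypropan-2-yl)peroxy]-3,5,7-trimethyl-15-phenylpentadecanal; 33 methylmagnesium bromide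
Product: 34 (2RS,4R,6S,8R)-4-[(2-methoxypropan-2-yl)peroxy]-4,6,8-trimethyl-16-phenylhexadecan-2-ol
Conditions: MeMgBr (1.2 equiv), Et2O, −78 °C; then pH 7 aq. buffer
Reagents that add atoms: methylmagnesium bromide C[Mg]Br
Why: Grignard addition to the aldehyde at −78 °C is much faster than attack on the hindered O–O bond flanked by two fully substituted carbons; both carbinol epimers are used because that centre is removed in the next step.

Step 19
Reactants: 34 (2RS,4R,6S,8R)-4-[(2-methoxypropan-2-yl)peroxy]-4,6,8-trimethyl-16-phenylhexadecan-2-ol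
Product: 35 (4R,6S,8R)-4-[(2-methoxypropan-2-yl)peroxy]-4,6,8-trimethyl-16-phenylhexadecan-2-one
Conditions: Dess–Martin periodinane, NaHCO3, CH2Cl2, 0 → 23 °C
Reagents that add atoms: none
Why: Buffered Dess–Martin oxidation removes the carbinol stereocentre and gives the β-peroxy methyl ketone under neutral conditions.

Step 20
Reactants: 35 (4R,6S,8R)-4-[(2-methoxypropan-2-yl)peroxy]-4,6,8-trimethyl-16-phenylhexadecan-2-one; 36 methanol
Product: 38 (3RS,5R)-5-[(2S,4R)-2,4-dimethyl-12-phenyldodecyl]-3-methoxy-3,5-dimethyl-1,2-dioxolane, via 1,2-dioxolan-3-ol 37 (not isolated)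
Conditions: p-TsOH·H2O (5 mol %), MeOH, 0 → 23 °C
Reagents that add atoms: methanol CO
Why: Acid-catalysed transketalisation frees the hydroperoxide, which closes 5-exo onto the ketone and is then converted into the methyl peroxyketal; C5 is untouched and both C3 epimers are usable because the next step passes through a planar cation.

Step 21
Reactants: 38 (3RS,5R)-5-[(2S,4R)-2,4-dimethyl-12-phenyldodecyl]-3-methoxy-3,5-dimethyl-1,2-dioxolane; 39 tert-butyl[(1-methoxyethenyl)oxy]dimethylsilane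
Product: 41 methyl 2-[(3R,5R)-5-[(2S,4R)-2,4-dimethyl-12-phenyldodecyl]-3,5-dimethyl-1,2-dioxolan-3-yl]acetate, via peroxycarbenium ion 40 (not isolated)
Conditions: TiCl4 (1.1 equiv), 39 (3 equiv), CH2Cl2, −78 °C; chromatographic separation of the C3 epimers
Reagents that add atoms: tert-butyl[(1-methoxyethenyl)oxy]dimethylsilane C=C(OC)O[Si](C)(C)C(C)(C)C
Why: TiCl4 ionises the peroxyketal to the peroxycarbenium ion, which the silyl ketene acetal traps in a Mukaiyama-type addition; C3 is created here with little facial bias (CH3 versus CH2R at C5), so roughly equal amounts of both C3 epimers are expected and the 3R,5R isomer (NOE between the two ring CH3 groups) is isolated by chromatography.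

Step 22
Reactants: 41 methyl 2-[(3R,5R)-5-[(2S,4R)-2,4-dimethyl-12-phenyldodecyl]-3,5-dimethyl-1,2-dioxolan-3-yl]acetate; 42 water
Product: 43 2-[(3R,5R)-5-[(2S,4R)-2,4-dimethyl-12-phenyldodecyl]-3,5-dimethyl-1,2-dioxolan-3-yl]acetic acid
Conditions: Candida rugosa lipase, pH 7.2 phosphate buffer–acetone 4:1, 30 °C
Reagents that add atoms: water O
Why: A lipase (a serine hydrolase that accepts lipophilic fatty esters) hydrolyses the methyl ester at neutral pH, so the peroxide and the C3 centre, which base could scramble by retro-peroxy-Michael ring opening, are untouched.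

**Compound list**
1 | (8-bromooctyl)benzene | BrCCCCCCCCc1ccccc1 | starting material
2 | lithium acetylide–ethylenediamine complex | [Li]C#C.NCCN | starting material
3 | 10-phenyldec-1-yne | C#CCCCCCCCCc1ccccc1 | intermediate
4 | trimethylaluminium | C[Al](C)C | starting material
5 | paraformaldehyde (monomer shown) | C=O | starting material
6 | dimethyl[(1E)-2-methyl-10-phenyldec-1-en-1-yl]alumane | C[Al](C)/C=C(\C)CCCCCCCCc1ccccc1 | intermediate (not isolated)
7 | lithium butyl(dimethyl)[(1E)-2-methyl-10-phenyldec-1-en-1-yl]aluminate | [Li+].CCCC[Al-](C)(C)/C=C(\C)CCCCCCCCc1ccccc1 | intermediate (not isolated)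
8 | (2E)-3-methyl-11-phenylundec-2-en-1-ol | OC/C=C(\C)CCCCCCCCc1ccccc1 | intermediate
9 | (3R)-3-methyl-11-phenylundecan-1-ol | C[C@H](CCCCCCCCc1ccccc1)CCO | intermediate
10 | (3R)-3-methyl-11-phenylundecanal | C[C@H](CCCCCCCCc1ccccc1)CC=O | intermediate
11 | dimethyl (1-diazo-2-oxopropyl)phosphonate | CC(=O)C(=[N+]=[N-])P(=O)(OC)OC | starting material
12 | (4R)-4-methyl-12-phenyldodec-1-yne | C[C@H](CCCCCCCCc1ccccc1)CC#C | intermediate
13 | dimethyl[(1E,4R)-2,4-dimethyl-12-phenyldodec-1-en-1-yl]alumane | C[C@H](CCCCCCCCc1ccccc1)C/C(C)=C/[Al](C)C | intermediate (not isolated)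
14 | lithium butyl(dimethyl)[(1E,4R)-2,4-dimethyl-12-phenyldodec-1-en-1-yl]aluminate | [Li+].C[C@H](CCCCCCCCc1ccccc1)C/C(C)=C/[Al-](C)(C)CCCC | intermediate (not isolated)
15 | (2E,5R)-3,5-dimethyl-13-phenyltridec-2-en-1-ol | C[C@H](CCCCCCCCc1ccccc1)C/C(C)=C/CO | intermediate
16 | (3S,5R)-3,5-dimethyl-13-phenyltridecan-1-ol | C[C@H](CCCCCCCCc1ccccc1)C[C@H](C)CCO | intermediate
17 | (3S,5R)-3,5-dimethyl-13-phenyltridecanal | C[C@H](CCCCCCCCc1ccccc1)C[C@H](C)CC=O | intermediate
18 | (4S,6R)-4,6-dimethyl-14-phenyltetradec-1-yne | C[C@H](CCCCCCCCc1ccccc1)C[C@H](C)CC#C | intermediate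
19 | dimethyl[(1E,4S,6R)-2,4,6-trimethyl-14-phenyltetradec-1-en-1-yl]alumane | C[C@H](CCCCCCCCc1ccccc1)C[C@H](C)C/C(C)=C/[Al](C)C | intermediate (not isolated)
20 | lithium butyl(dimethyl)[(1E,4S,6R)-2,4,6-trimethyl-14-phenyltetradec-1-en-1-yl]aluminate | [Li+].C[C@H](CCCCCCCCc1ccccc1)C[C@H](C)C/C(C)=C/[Al-](C)(C)CCCC | intermediate (not isolated)
21 | (2E,5S,7R)-3,5,7-trimethyl-15-phenylpentadec-2-en-1-ol | C[C@H](CCCCCCCCc1ccccc1)C[C@H](C)C/C(C)=C/CO | intermediate
22 | tert-butyl hydroperoxide | CC(C)(C)OO | starting material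
23 | [(2S,3S)-3-[(2S,4R)-2,4-dimethyl-12-phenyldodecyl]-3-methyloxiran-2-yl]methanol | C[C@H](CCCCCCCCc1ccccc1)C[C@H](C)C[C@]2(C)O[C@H]2CO | intermediate
24 | (3S,5S,7R)-3,5,7-trimethyl-15-phenylpentadecane-1,3-diol | C[C@H](CCCCCCCCc1ccccc1)C[C@H](C)C[C@](C)(O)CCO | intermediate
25 | 4-methylbenzenesulfonyl chloride | Cc1ccc(cc1)S(=O)(=O)Cl | starting material
26 | (3S,5S,7R)-3-hydroxy-3,5,7-trimethyl-15-phenylpentadecyl 4-methylbenzenesulfonate | C[C@H](CCCCCCCCc1ccccc1)C[C@H](C)C[C@](C)(O)CCOS(=O)(=O)c2ccc(C)cc2 | intermediate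
27 | (2S)-2-[(2S,4R)-2,4-dimethyl-12-phenyldodecyl]-2-methyloxetane | C[C@H](CCCCCCCCc1ccccc1)C[C@H](C)C[C@@]2(C)CCO2 | intermediate
28 | hydrogen peroxide | OO | starting material
29 | (3R,5S,7R)-3-hydroperoxy-3,5,7-trimethyl-15-phenylpentadecan-1-ol | C[C@H](CCCCCCCCc1ccccc1)C[C@H](C)C[C@@](C)(OO)CCO | intermediate
30 | 2-methoxypropene | COC(C)=C | starting material
31 | (3R,5S,7R)-3-[(2-methoxypropan-2-yl)peroxy]-3,5,7-trimethyl-15-phenylpentadecan-1-ol | C[C@H](CCCCCCCCc1ccccc1)C[C@H](C)C[C@@](C)(OOC(C)(C)OC)CCO | intermediate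
32 | (3R,5S,7R)-3-[(2-methoxypropan-2-yl)peroxy]-3,5,7-trimethyl-15-phenylpentadecanal | C[C@H](CCCCCCCCc1ccccc1)C[C@H](C)C[C@@](C)(OOC(C)(C)OC)CC=O | intermediate
33 | methylmagnesium bromide | C[Mg]Br | starting material
34 | (2RS,4R,6S,8R)-4-[(2-methoxypropan-2-yl)peroxy]-4,6,8-trimethyl-16-phenylhexadecan-2-ol | C[C@H](CCCCCCCCc1ccccc1)C[C@H](C)C[C@@](C)(OOC(C)(C)OC)CC(C)O | intermediate
35 | (4R,6S,8R)-4-[(2-methoxypropan-2-yl)peroxy]-4,6,8-trimethyl-16-phenylhexadecan-2-one | C[C@H](CCCCCCCCc1ccccc1)C[C@H](C)C[C@@](C)(OOC(C)(C)OC)CC(C)=O | intermediate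
36 | methanol | CO | starting material
37 | (3RS,5R)-5-[(2S,4R)-2,4-dimethyl-12-phenyldodecyl]-3,5-dimethyl-1,2-dioxolan-3-ol | C[C@H](CCCCCCCCc1ccccc1)C[C@H](C)C[C@]1(C)CC(C)(O)OO1 | intermediate (not isolated)
38 | (3RS,5R)-5-[(2S,4R)-2,4-dimethyl-12-phenyldodecyl]-3-methoxy-3,5-dimethyl-1,2-dioxolane | C[C@H](CCCCCCCCc1ccccc1)C[C@H](C)C[C@]1(C)CC(C)(OC)OO1 | intermediate
39 | tert-butyl[(1-methoxyethenyl)oxy]dimethylsilane | C=C(OC)O[Si](C)(C)C(C)(C)C | starting material
40 | (5R)-5-[(2S,4R)-2,4-dimethyl-12-phenyldodecyl]-3,5-dimethyl-4,5-dihydro-1,2-dioxol-2-ium (peroxycarbenium ion) | C[C@H](CCCCCCCCc1ccccc1)C[C@H](C)C[C@]1(C)CC(C)=[O+]O1 | intermediate (not isolated)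
41 | methyl 2-[(3R,5R)-5-[(2S,4R)-2,4-dimethyl-12-phenyldodecyl]-3,5-dimethyl-1,2-dioxolan-3-yl]acetate | C[C@H](CCCCCCCCc1ccccc1)C[C@H](C)C[C@]1(C)C[C@](C)(CC(=O)OC)OO1 | intermediate
42 | water | O | starting material
43 | 2-[(3R,5R)-5-[(2S,4R)-2,4-dimethyl-12-phenyldodecyl]-3,5-dimethyl-1,2-dioxolan-3-yl]acetic acid | C[C@H](CCCCCCCCc1ccccc1)C[C@H](C)C[C@]1(C)C[C@](C)(CC(=O)O)OO1 | target

**Totals**
Total step count: 22. Longest linear sequence: 22 steps (fully linear from 1).

**Three steps most likely to fail**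

Step 21 (C3–C bond formation). The cation has almost no facial bias, so at best about half of the material is the wanted 3R epimer, and the ketene acetal can be consumed by TiCl4 before it traps the cation. Fallback: it sets out from 38 and comes back at 43. SnCl4 with allyltrimethylsilane in CH2Cl2 at −78 °C (Hosomi–Sakurai trapping of the same cation by a more robust nucleophile) gives (3S,5R)-5-[(2S,4R)-2,4-dimethyl-12-phenyldodecyl]-3,5-dimethyl-3-(prop-2-en-1-yl)-1,2-dioxolane F7, whose C3 epimer is removed by chromatography. Ozonolysis (O3, CH2Cl2, −78 °C; Me2S) gives 2-[(3R,5R)-5-[(2S,4R)-2,4-dimethyl-12-phenyldodecyl]-3,5-dimethyl-1,2-dioxolan-3-yl]acetaldehyde F8, and Pinnick oxidation (NaClO2, NaH2PO4, 2-methyl-2-butene, t-BuOH–H2O) gives 43.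

Step 18 (Grignard addition next to a peroxide). MeMgBr may attack the O–O bond or trigger β-elimination of the peroxide from the aldehyde enolate. Fallback: it sets out from 23 and comes back at 34, with the methyl group put in before any peroxide exists. Dess–Martin oxidation of 23 gives (2R,3S)-3-[(2S,4R)-2,4-dimethyl-12-phenyldodecyl]-3-methyloxirane-2-carbaldehyde F1. MeMgBr at −78 °C gives (1RS)-1-[(2S,3S)-3-[(2S,4R)-2,4-dimethyl-12-phenyldodecyl]-3-methyloxiran-2-yl]ethan-1-ol F2. NaAlH2(OCH2CH2OCH3)2 gives (2RS,4S,6S,8R)-4,6,8-trimethyl-16-phenylhexadecane-2,4-diol F3. MsCl/Et3N gives (2RS,4S,6S,8R)-4-hydroxy-4,6,8-trimethyl-16-phenylhexadecan-2-yl methanesulfonate F4, and KOtBu closes (2S,4RS)-2-[(2S,4R)-2,4-dimethyl-12-phenyldodecyl]-2,4-dimethyloxetane F5. H2O2/TMSOTf opens F5 at the tertiary carbon with inversion to (2RS,4R,6S,8R)-4-hydroperoxy-4,6,8-trimethyl-16-phenylhexadecan-2-ol F6, and 2-methoxypropene/PPTS then gives 34.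

Step 22 (enzymatic hydrolysis). The ester CH2 sits next to a quaternary ring carbon on a very lipophilic substrate, so the lipase may turn over slowly or not at all. Fallback: it sets out from 38 and comes back at 43. TiCl4 with 1-(ethylsulfanyl)-1-(trimethylsilyloxy)ethene gives S-ethyl 2-[(3R,5R)-5-[(2S,4R)-2,4-dimethyl-12-phenyldodecyl]-3,5-dimethyl-1,2-dioxolan-3-yl]ethanethioate F9 (3R epimer separated as before). AgOSO2CF3 with 2,6-lutidine in wet THF then cleaves the thioester by thiophilic activation at neutral pH to give 43.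

**Further compounds**
F1 | step 18 | (2R,3S)-3-[(2S,4R)-2,4-dimethyl-12-phenyldodecyl]-3-methyloxirane-2-carbaldehyde | C[C@H](CCCCCCCCc1ccccc1)C[C@H](C)C[C@]2(C)O[C@H]2C=O
F2 | step 18 | (1RS)-1-[(2S,3S)-3-[(2S,4R)-2,4-dimethyl-12-phenyldodecyl]-3-methyloxiran-2-yl]ethan-1-ol | C[C@H](CCCCCCCCc1ccccc1)C[C@H](C)C[C@]2(C)O[C@H]2C(C)O
F3 | step 18 | (2RS,4S,6S,8R)-4,6,8-trimethyl-16-phenylhexadecane-2,4-diol | C[C@H](CCCCCCCCc1ccccc1)C[C@H](C)C[C@](C)(O)CC(C)O
F4 | step 18 | (2RS,4S,6S,8R)-4-hydroxy-4,6,8-trimethyl-16-phenylhexadecan-2-yl methanesulfonate | C[C@H](CCCCCCCCc1ccccc1)C[C@H](C)C[C@](C)(O)CC(C)OS(C)(=O)=O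
F5 | step 18 | (2S,4RS)-2-[(2S,4R)-2,4-dimethyl-12-phenyldodecyl]-2,4-dimethyloxetane | C[C@H](CCCCCCCCc1ccccc1)C[C@H](C)C[C@@]2(C)CC(C)O2
F6 | step 18 | (2RS,4R,6S,8R)-4-hydroperoxy-4,6,8-trimethyl-16-phenylhexadecan-2-ol | C[C@H](CCCCCCCCc1ccccc1)C[C@H](C)C[C@@](C)(OO)CC(C)O
F7 | step 21 | (3S,5R)-5-[(2S,4R)-2,4-dimethyl-12-phenyldodecyl]-3,5-dimethyl-3-(prop-2-en-1-yl)-1,2-dioxolane | C[C@H](CCCCCCCCc1ccccc1)C[C@H](C)C[C@]1(C)C[C@](C)(CC=C)OO1
F8 | step 21 | 2-[(3R,5R)-5-[(2S,4R)-2,4-dimethyl-12-phenyldodecyl]-3,5-dimethyl-1,2-dioxolan-3-yl]acetaldehyde | C[C@H](CCCCCCCCc1ccccc1)C[C@H](C)C[C@]1(C)C[C@](C)(CC=O)OO1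
F9 | step 22 | S-ethyl 2-[(3R,5R)-5-[(2S,4R)-2,4-dimethyl-12-phenyldodecyl]-3,5-dimethyl-1,2-dioxolan-3-yl]ethanethioate | C[C@H](CCCCCCCCc1ccccc1)C[C@H](C)C[C@]1(C)C[C@](C)(CC(=O)SCC)OO1
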